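## Structural features

The target is a trimeric acylphloroglucinol: three fully substituted benzene rings (A, B, C) joined only by two methylene bridges, B3–CH2–A1 and B5–CH2–C1. Ring B is a 2,4,6-trihydroxyphenyl ketone whose B1 acyl group is (R)-2-methylbutanoyl. Rings A and C are the same 2,6-dihydroxy-4-methoxy-3-methyl-5-acylphenyl unit, with acetyl on ring A and 2-methylpropanoyl on ring C. The only stereocentre is the α-carbon of the B1 ketone; it has no stereogenic neighbour, so the stereochemical task is to bring it in from (R)-2-methylbutanoic acid and never let that ketone enolise. Fragile elements are this enolisable centre, the seven free phenols (air oxidation), and the diarylmethane bridges, which strong acid or base can cleave and scramble by retro-Friedel–Crafts or quinone-methide pathways. The real difficulty is the lack of symmetry: the arms differ only in a remote acyl group, so hanging them on a preformed ring B would require statistical differentiation of B3 and B5, and each outer ring needs one particular oxygen (A4, C4) methylated while its neighbours stay free. Ring B alternates oxygen and carbon substituents all the way round (B2–O, B3–C, B4–O, B5–C, B6–O, B1–acyl). The key step exploits this: a four-carbon 1,1,3-trioxygenated diene (B2–B3–B4–B5, already carrying both arms) joined to a two-carbon β-alkoxy ynone (B6 with its oxygen, B1 with the chiral acyl group) delivers exactly this pattern.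

## Logic of the disconnections

**33 ⇒ 32.** Cut: five phenolic O–CH2Ph bonds (B6 and the four outer-ring oxygens flanking the bridges). The free polyphenol is oxidisable, and free hydroxyls ortho to the bridges would cyclise onto the keto ester in earlier intermediates; benzyl ethers answer both and fall in one operation. Demand: a neutral hydrogenolysis that leaves aryl ketones, bridges and the stereocentre alone.

**32 ⇒ 21 + 30.** Cut: B5–B6 and B1–B2, which opens ring B. The alternating O/C pattern maps onto an electron-rich diene and a push–pull alkyne; the cut is convergent, the two arms are told apart before the ring exists, and the stereocentre arrives ready-made in the small partner. Gain: ring B, its three oxygens and the union of three fragments in one step. Demand: head-to-tail regiochemistry, loss of methanol rather than of benzyl alcohol, and a neutral thermal window below the temperature at which the benzyl alkynyl ether of 30 rearranges.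

**30 ⇒ 24 + 27; 24 ⇒ 22; 27 ⇒ 25.** Cut: the carbonyl–alkyne bond, then the amide C–N bond and the vinyl C–O bond. An N-methoxy-N-methylamide takes one acetylide only and keeps the ketone masked as a tetrahedral adduct until quench. Gain: the chiral pool acid 22 and the simple alcohol 25. Demand: the free ketone must never meet base, and the alkynyl ether must stay cold.

**21 ⇒ 20.** Cut: three O–Si bonds. The keto ester is the stable storage form. The design point is that a free methyl ketone on ring A cannot survive any enol silylation that makes the diene, so 21 carries that ketone deliberately as its trimethylsilyl enol ether, which the acid work-up of the key step returns. Demand: complete enolisation towards C4, (3Z) geometry of the C3=C4 enol ether (hydrogen inside the diene), the hindered isopropyl ketone untouched, strictly anhydrous handling.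

**20 ⇒ 18 + 15.** Cut: the C2–CH2 bond to ring A. C2 is the most acidic site and is alkylated under mild base, which the acetyl group of 15 tolerates. Demand: C- rather than O-alkylation, and one alkylation only.

**18 ⇒ 16 + 8.** Cut: the C4–CH2 bond to ring C. The strongly basic dianion step is given to the arm whose ketone is hindered and poorly enolisable; the methyl-ketone arm is kept for the mild step above, and this order is what differentiates the arms. Gain: a commodity keto ester and a benzylic bromide. Demand: displacement faster than proton transfer or carbonyl addition.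

**8 ⇒ 7 ⇒ 6 ⇒ 4 and 15 ⇒ 14 ⇒ 13 ⇒ 11.** Cut: C–Br, then the carbinol C–H (redox), then the ring–CHO bond. Each of 4 and 11 has one free ring position, flanked by both benzyloxy groups, so electrophilic formylation is regiochemically unambiguous. Demand: formylation of the ring and not of the ketone side chain (critical for 11), reduction of the aldehyde only, and bromides used fresh.

**4 ⇒ 3 ⇒ 2 and 11 ⇒ 10 ⇒ 9.** Cut: the O–CH3 bond, then two O–CH2Ph bonds. The three hydroxyls differ: the para one is not hydrogen-bonded, and of the two chelating ortho ones, one is buttressed by the ring methyl. Alkylating in order of reactivity leaves the methyl group for the last, most hindered oxygen. Demand: site selectivity in the second benzylation.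

**2 ⇒ 1.** Cut: the ring–acyl bond. The two free positions of 1 are equivalent, so Friedel–Crafts acylation is unambiguous; 9 is bought at the same stage. Demand: mono-acylation.

## Other disconnections considered

**Alternative 1:** The cut is at the two methoxy oxygens: the A4–O and C4–O bonds are made last, from C–H bonds. Forward, the heptaacetate A2 (hydrogen at A4 and C4) would be treated with Pd(OAc)2 and K2S2O8 in trifluoroacetic acid. Each outer-ring ketone would direct cyclopalladation by divalent palladium to its single ortho C–H bond, K2S2O8 would raise the palladacycle to tetravalent palladium, and C–O reductive elimination with loss of the trifluoroacetyl group on work-up would give the diol A1. A1 is formulated here with the (R)-2-methylbutanoyl group in place at B1, between two acetoxy groups. A version with hydrogen at B1 would not be the same trimer: it would postpone the acylation, and with it the stereocentre, to a fully acetylated, electron-poor ring for which no mild acylation exists.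
- In its favour: the ketone places the oxygen that becomes the methyl ether without ambiguity. That is better than the chosen plan, where the distinction rests on the different reactivity of two ortho hydroxyls (steps 2 and 7). The outer rings would start from simpler resorcinol-type ketones, so the step count would probably be equal or lower.
- Against it here: two C–H oxidations must both go to completion on one molecule in hot trifluoroacetic acid with a strong oxidant. Seven aryl acetates can exchange with the solvent, the two diarylmethane CH2 groups are oxidisable, and the ketone-α stereocentre would sit for hours in an enolising acid. Afterwards two new phenols must be methylated with base beside seven acetates, which invites acyl migration.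
- Comparison: structurally it decorates a finished skeleton and leaves the two-different-arms problem on ring B unsolved, while the chosen plan builds ring B with the arms already distinguished. Mechanistically it is oxidative and strongly acidic against thermal and neutral. It is equal or better on step count and on regiocontrol of the methoxy site, and worse on the safety of the stereocentre and the bridges.

**Alternative 2:** The cut is at the three aryl–oxygen bonds of ring B (B2–O, B4–O, B6–O). Forward, the 2,4,6-trifluoro-3,5-bis(arylmethyl)benzoate A4 would be treated with potassium benzyloxide in a dipolar aprotic solvent; three addition–elimination sequences through Meisenheimer adducts would give the tris(benzyloxy) ester A3.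
- In its favour: ring B needs no construction and its pattern is fixed by the symmetry of a cheap trifluoroarene, which is equal to the chosen plan in certainty. The arms could be attached one after the other by metalation between two fluorines. All intermediates would be bench-stable with no moisture-sensitive diene, so in handling it is better than the chosen plan.
- Against it here: only one ester activates the ring, and each benzyloxy group that enters deactivates it further. The third displacement would need forcing conditions with a strongly basic alkoxide, which the enolisable ketones of both arms and the acidic diarylmethane CH2 groups would not tolerate. A3 also still lacks the B1 ketone: turning a di-ortho-substituted ester into the (R)-2-methylbutanoyl ketone means forming the C–C bond next to the stereocentre with a sec-butyl nucleophile, with no stereocontrol in sight, so the chiral-pool acid could not be used.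
- Comparison: convergence is similar up to A3, but the stereocentre is unsolved. The mechanism is anionic and strongly basic against thermal and neutral. Step economy is similar before the key step and clearly worse after it (at least three steps to the ketone plus hydrogenolysis, against one).

**Alternative 3:** The cut opens ring C at its 2–3 and 5–6 bonds. Forward, the trimethylsilyl dienol ether A7 would attack the arm-substituted malonyl dichloride A6 first through its γ-carbon and then through its α-carbon; two C-acylations and enolisation would give A5 with the ring C hydroxyls free.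
- In its favour: the methoxy, methyl and acyl groups of ring C would be set from acyclic pieces with no ambiguity, which is better than the selective O-alkylation of the chosen plan for that ring. Ring C would need no deprotection. The conditions are base-free, so the stereocentre would be about as safe as in the chosen key step (equal).
- Against it here: A6 is the most advanced intermediate of its route, carrying rings A and B and the stereocentre, as a bis(acid chloride) with an acidic α-hydrogen that is prone to ketene formation. The second acylation must go through carbon, whereas closure through oxygen to a pyranone is the usual fate of malonyl dichlorides with enol derivatives. The HCl set free is a further burden. The step solves ring C only; ring B, its three benzyl ethers and the bridge to ring A must be made by other means.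
- Comparison: the approach is linear where the chosen plan is convergent, and its riskiest step comes last on the most valuable material. Mechanistically it is a double electrophilic acylation against a single cycloaddition that forms both bonds with matched polarity. It is worse in step economy.

Key step: step 18

Remark on the chemistry: ketone 9 is taken as a purchasable compound; should it not be in stock, the conditions of step 1 with acetyl chloride in place of 2-methylpropanoyl chloride give it from 1.

## Route

Step 1
Reactants: 1 2-methylbenzene-1,3,5-triol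
Product: 2 2-methyl-1-(2,4,6-trihydroxy-3-methylphenyl)propan-1-one
Conditions: 2-methylpropanoyl chloride (1.05 equiv), AlCl3 (3.5 equiv), CH2Cl2–MeNO2, 0 °C → rt
Reagents that add atoms: 2-methylpropanoyl chloride, CC(C)C(Cl)=O
Why: Friedel–Crafts acylation of a phloroglucinol; the two free ring positions of 1 are equivalent, so a single mono-ketone should form, and the first acyl group deactivates the ring against a second.

Step 2
Reactants: 2 2-methyl-1-(2,4,6-trihydroxy-3-methylphenyl)propan-1-one
Product: 3 1-[4,6-bis(benzyloxy)-2-hydroxy-3-methylphenyl]-2-methylpropan-1-one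
Conditions: BnBr (2.1 equiv), K2CO3 (2.5 equiv), acetone, 50 °C
Reagents that add atoms: benzyl bromide, BrCc1ccccc1
Why: Williamson etherification; the para hydroxyl (most acidic, not hydrogen-bonded) should react first, and of the two chelating ortho hydroxyls the one next to the ring hydrogen should react before the one wedged between methyl and acyl, which keeps the stronger hydrogen bond to the ketone and is left free.

Step 3
Reactants: 3 1-[4,6-bis(benzyloxy)-2-hydroxy-3-methylphenyl]-2-methylpropan-1-one
Product: 4 1-[4,6-bis(benzyloxy)-2-methoxy-3-methylphenyl]-2-methylpropan-1-one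
Conditions: MeI (3 equiv), K2CO3 (3 equiv), DMF, 50 °C
Reagents that add atoms: iodomethane, CI
Why: Williamson methylation of the remaining chelated phenol in a dipolar aprotic solvent; carbonate does not enolise the ketone, and the di-ortho-substituted ketone that results is twisted out of conjugation and shielded, which protects it in later steps.

Step 4
Reactants: 4 1-[4,6-bis(benzyloxy)-2-methoxy-3-methylphenyl]-2-methylpropan-1-one
Product: 6 2,6-bis(benzyloxy)-4-methoxy-3-methyl-5-(2-methylpropanoyl)benzaldehyde, via aryl iminium chloride 5 (not isolated)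
Conditions: POCl3 (2.5 equiv), DMF, 0 → 50 °C; then aq. NaOAc
Reagents that add atoms: N,N-dimethylformamide, CN(C)C=O; water, O
Why: Vilsmeier–Haack formylation at the only free ring position, which is ortho to two benzyloxy groups and para to the methoxy group; benzyl ethers tolerate the reagent, the isopropyl ketone has no α-methylene to be chloroformylated, and 5 is hydrolysed on buffered work-up.

Step 5
Reactants: 6 2,6-bis(benzyloxy)-4-methoxy-3-methyl-5-(2-methylpropanoyl)benzaldehyde
Product: 7 1-[2,4-bis(benzyloxy)-3-(hydroxymethyl)-6-methoxy-5-methylphenyl]-2-methylpropan-1-one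
Conditions: NaBH4 (0.6 equiv), THF–MeOH, 0 °C
Reagents that add atoms: none
Why: Chemoselective borohydride reduction; the aldehyde should be reduced much faster than the twisted, di-ortho-substituted aryl ketone.

Step 6
Reactants: 7 1-[2,4-bis(benzyloxy)-3-(hydroxymethyl)-6-methoxy-5-methylphenyl]-2-methylpropan-1-one
Product: 8 1-[2,4-bis(benzyloxy)-3-(bromomethyl)-6-methoxy-5-methylphenyl]-2-methylpropan-1-one
Conditions: PBr3 (0.4 equiv), CH2Cl2, 0 °C; used crude
Reagents that add atoms: phosphorus tribromide, BrP(Br)Br
Why: Bromination of a benzylic alcohol through its phosphite ester; the electron-rich 2,6-dialkoxybenzyl bromide is reactive and is taken on without chromatography.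

Step 7
Reactants: 9 1-(2,4,6-trihydroxy-3-methylphenyl)ethanone
Product: 10 1-[4,6-bis(benzyloxy)-2-hydroxy-3-methylphenyl]ethanone
Conditions: BnBr (2.1 equiv), K2CO3 (2.5 equiv), acetone, 50 °C
Reagents that add atoms: benzyl bromide, BrCc1ccccc1
Why: Williamson etherification with the same site selectivity as in step 2: para hydroxyl first, then the less hindered ortho hydroxyl, leaving the one between methyl and acetyl.

Step 8
Reactants: 10 1-[4,6-bis(benzyloxy)-2-hydroxy-3-methylphenyl]ethanone
Product: 11 1-[4,6-bis(benzyloxy)-2-methoxy-3-methylphenyl]ethanone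
Conditions: MeI (3 equiv), K2CO3 (3 equiv), DMF, 50 °C
Reagents that add atoms: iodomethane, CI
Why: Williamson methylation of the chelated phenol; carbonate is too weak to enolise the methyl ketone, so C-methylation should not compete.

Step 9
Reactants: 11 1-[4,6-bis(benzyloxy)-2-methoxy-3-methylphenyl]ethanone
Product: 13 3-acetyl-2,6-bis(benzyloxy)-4-methoxy-5-methylbenzaldehyde, via aryl iminium chloride 12 (not isolated)
Conditions: POCl3 (2.0 equiv), DMF, 0 → 35 °C; then aq. NaOAc
Reagents that add atoms: N,N-dimethylformamide, CN(C)C=O; water, O
Why: Vilsmeier–Haack formylation of the single free, triply oxygen-activated ring position; the temperature is kept low because ring formylation of a trialkoxyarene should be faster than chloroformylation of the twisted methyl ketone, which normally needs heating.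

Step 10
Reactants: 13 3-acetyl-2,6-bis(benzyloxy)-4-methoxy-5-methylbenzaldehyde
Product: 14 1-[2,4-bis(benzyloxy)-3-(hydroxymethyl)-6-methoxy-5-methylphenyl]ethanone
Conditions: NaBH4 (0.5 equiv), THF–MeOH, −10 °C
Reagents that add atoms: none
Why: Chemoselective borohydride reduction of the aldehyde; the di-ortho-substituted methyl ketone reacts more slowly, and low temperature and limiting hydride keep it intact.

Step 11
Reactants: 14 1-[2,4-bis(benzyloxy)-3-(hydroxymethyl)-6-methoxy-5-methylphenyl]ethanone
Product: 15 1-[2,4-bis(benzyloxy)-3-(bromomethyl)-6-methoxy-5-methylphenyl]ethanone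
Conditions: PBr3 (0.4 equiv), CH2Cl2, 0 °C; used crude
Reagents that add atoms: phosphorus tribromide, BrP(Br)Br
Why: Bromination of a benzylic alcohol as in step 6; the bromide is used at once.

Step 12
Reactants: 16 methyl acetoacetate; 8 1-[2,4-bis(benzyloxy)-3-(bromomethyl)-6-methoxy-5-methylphenyl]-2-methylpropan-1-one
Product: 18 methyl 5-[2,6-bis(benzyloxy)-4-methoxy-3-methyl-5-(2-methylpropanoyl)phenyl]-3-oxopentanoate, via methyl acetoacetate dianion 17 (not isolated)
Conditions: 16 (1.5 equiv), NaH (1.6 equiv), THF, 0 °C; n-BuLi (1.5 equiv), 0 °C; then 8, −78 → 0 °C; aq. NH4Cl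
Reagents that add atoms: none
Why: γ-Alkylation of the acetoacetate dianion, whose terminal carbanion is the more nucleophilic site and displaces the benzylic bromide; the isopropyl ketone of 8 is shielded by two ortho substituents and its α-hydrogen is less acidic than the conjugate acid of the dianion, so neither addition nor proton transfer should compete.

Step 13
Reactants: 18 methyl 5-[2,6-bis(benzyloxy)-4-methoxy-3-methyl-5-(2-methylpropanoyl)phenyl]-3-oxopentanoate; 15 1-[2,4-bis(benzyloxy)-3-(bromomethyl)-6-methoxy-5-methylphenyl]ethanone
Product: 20 methyl (2RS)-2-{[3-acetyl-2,6-bis(benzyloxy)-4-methoxy-5-methylphenyl]methyl}-5-[2,6-bis(benzyloxy)-4-methoxy-3-methyl-5-(2-methylpropanoyl)phenyl]-3-oxopentanoate, via sodium enolate 19 (not isolated)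
Conditions: NaH (1.0 equiv), THF–DMF, 0 °C; then 15 (1.05 equiv), 0 °C → rt
Reagents that add atoms: none
Why: C-Alkylation of a β-keto ester enolate; the stabilised enolate is too weak a base to touch either aryl ketone, a second alkylation is sterically disfavoured, and the new C2 stereocentre forms racemic without consequence because it becomes sp2 in step 14.

Step 14
Reactants: 20 methyl (2RS)-2-{[3-acetyl-2,6-bis(benzyloxy)-4-methoxy-5-methylphenyl]methyl}-5-[2,6-bis(benzyloxy)-4-methoxy-3-methyl-5-(2-methylpropanoyl)phenyl]-3-oxopentanoate
Product: 21 (3Z)-1-methoxy-1,3-bis(trimethylsilyloxy)penta-1,3-diene bearing at C5 the 2,6-bis(benzyloxy)-4-methoxy-3-methyl-5-(2-methylpropanoyl)phenyl group and at C2 the [2,6-bis(benzyloxy)-4-methoxy-3-methyl-5-(1-trimethylsilyloxyethenyl)phenyl]methyl group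
Conditions: TMSOTf (3.6 equiv), Et3N (4.5 equiv), Et2O, 0 °C → rt; pentane extraction under argon, used crude
Reagents that add atoms: trimethylsilyl trifluoromethanesulfonate, C[Si](C)(C)OS(=O)(=O)C(F)(F)F
Why: Soft enolisation (O-silylation, then deprotonation by the amine), the standard one-flask route from acetoacetates to 1-alkoxy-1,3-bis(silyloxy)dienes; the ring A methyl ketone is silylated under the same conditions and is deliberately carried as its enol ether, while the hindered isopropyl ketone should remain. The equilibrating conditions favour the (3Z) enol ether, which has hydrogen on the inner face of the diene.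

Step 15
Reactants: 22 (2R)-2-methylbutanoic acid
Product: 24 (2R)-N-methoxy-N,2-dimethylbutanamide, via acyl imidazole 23 (not isolated)
Conditions: CDI (1.1 equiv), CH2Cl2, 0 °C → rt; then MeNH(OMe)·HCl (1.3 equiv), rt
Reagents that add atoms: N,O-dimethylhydroxylamine hydrochloride, CNOC.Cl
Why: Amide formation through the acyl imidazole; no acid chloride, ketene or strong base is involved, so the α-stereocentre should be untouched.

Step 16
Reactants: 25 benzyl alcohol
Product: 27 benzyl (E)-1,2-dichlorovinyl ether, via potassium benzyloxide 26 (not isolated)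
Conditions: KH (1.1 equiv), THF, 0 °C; trichloroethene (1.1 equiv), −50 °C → rt
Reagents that add atoms: trichloroethene, ClC=C(Cl)Cl
Why: Known preparation of 1,2-dichlorovinyl ethers: net vinylic substitution of chloride by the alkoxide through elimination–addition, with anti addition giving the (E) ether.

Step 17
Reactants: 27 benzyl (E)-1,2-dichlorovinyl ether; 24 (2R)-N-methoxy-N,2-dimethylbutanamide
Product: 30 (4R)-1-(benzyloxy)-4-methylhex-1-yn-3-one, via lithium benzyloxyacetylide 28 (not isolated), via lithium hemiaminal alkoxide 29 (not isolated)
Conditions: 27 (1.3 equiv), n-BuLi (2.6 equiv), THF, −78 °C; then 24, −78 → −30 °C; inverse quench into cold aq. NaH2PO4; kept below 0 °C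
Reagents that add atoms: none
Why: n-BuLi eliminates HCl from 27 and exchanges the remaining chlorine for lithium to give the alkoxyacetylide; its addition to the N-methoxy-N-methylamide (Weinreb-type ketone synthesis) stops at the chelated adduct 29, so the ketone and its acidic α-hydrogen appear only on the weakly acidic quench, which also protonates the liberated amine before it can add to the ynone. The product is kept cold because benzyl alkynyl ethers can rearrange sigmatropically on warming.

Step 18
Reactants: 21 the tris(silyl) diene of step 14; 30 (4R)-1-(benzyloxy)-4-methylhex-1-yn-3-one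
Product: 32 (2R)-1-[3-{[3-acetyl-2,6-bis(benzyloxy)-4-methoxy-5-methylphenyl]methyl}-6-(benzyloxy)-5-{[2,6-bis(benzyloxy)-4-methoxy-3-methyl-5-(2-methylpropanoyl)phenyl]methyl}-2,4-dihydroxyphenyl]-2-methylbutan-1-one, via cyclohexa-1,4-diene cycloadduct 31 (not isolated)
Conditions: 30 (1.3 equiv), toluene (1 M), argon, −20 → 25 °C, at most 40 °C; then 1 M HCl–THF, 0 °C
Reagents that add atoms: none
Why: Normal-demand Diels–Alder reaction: the diene terminus C4 of 21 bonds to the benzyloxy-bearing alkyne carbon of 30 (B5–B6) and the ketene-acetal carbon C1 to the acyl-bearing carbon (B1–B2), giving the cyclohexa-1,4-diene 31; acid work-up then removes methanol across B2/B5 and all three silyl groups, which aromatises ring B, frees the B2 and B4 phenols and returns the ring A acetyl group. The closest known reaction type is the benzannulation of 1-alkoxy-1,3-bis(silyloxy)-1,3-dienes with acetylenic ketones and esters to resorcinols by cycloaddition and loss of alcohol. Ring B, a six-membered carbocycle, is closed by both new σ-bonds in a suprafacial, probably asynchronous [4+2] event; should the process be stepwise, a vinylogous Mukaiyama–Michael addition (B5–B6) is followed by six-membered ring closure of the allenyl enolate carbon onto the silylated ester carbon (B1–B2), with the same outcome. No stereocentre is created that survives: B2 and B5 of 31 are sp3 but both become aromatic, and the α-stereocentre of 30 is a spectator that meets neither base nor heat above 40 °C, the hydrolytic work-up being brief and cold. The step needs head-to-tail regioselectivity, secured by matched polarisation: the three oxygen donors put the largest HOMO coefficient on C4 of the diene, and the carbonyl group puts the largest LUMO coefficient on the β-carbon of the ynone. It needs chemoselectivity, secured by the C2 substituent, which blocks the alternative closure of C2 onto the ketone carbonyl, and by the far lower nucleophilicity of the ring A silyl enol ether compared with the ketene acetal diene. It needs the s-cis conformer, secured by the (3Z) geometry that turns hydrogen, not the benzylic chain, into the diene cavity. Aromatisation must expel methanol and not benzyl alcohol, which is assured because only B2 carries leaving groups on an sp3 carbon while the B6 oxygen sits on an sp2 carbon and so stays as the benzyl ether.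

Step 19
Reactants: 32 the penta-O-benzyl trimer of step 18
Product: 33 (2R)-1-[3-[(3-acetyl-2,6-dihydroxy-4-methoxy-5-methylphenyl)methyl]-2,4,6-trihydroxy-5-{[2,6-dihydroxy-4-methoxy-3-methyl-5-(2-methylpropanoyl)phenyl]methyl}phenyl]-2-methylbutan-1-one
Conditions: H2 (1 atm), Pd/C (10% palladium on carbon), EtOAc–MeOH, rt; degassed solvents, filtration under argon
Reagents that add atoms: none
Why: Hydrogenolysis of five aryl benzyl ethers under neutral conditions; chelated electron-rich aryl ketones and diarylmethane bridges should not be reduced at atmospheric pressure, and with neither acid nor base present the stereocentre α to the B1 ketone is retained.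

## Compound list

1 | 2-methylbenzene-1,3,5-triol | Cc1c(O)cc(O)cc1O | starting material
2 | 2-methyl-1-(2,4,6-trihydroxy-3-methylphenyl)propan-1-one | CC(C)C(=O)c1c(O)cc(O)c(C)c1O | intermediate
3 | 1-[4,6-bis(benzyloxy)-2-hydroxy-3-methylphenyl]-2-methylpropan-1-one | CC(C)C(=O)c1c(OCc2ccccc2)cc(OCc2ccccc2)c(C)c1O | intermediate
4 | 1-[4,6-bis(benzyloxy)-2-methoxy-3-methylphenyl]-2-methylpropan-1-one | CC(C)C(=O)c1c(OCc2ccccc2)cc(OCc2ccccc2)c(C)c1OC | intermediate
5 | N-{[2,6-bis(benzyloxy)-4-methoxy-3-methyl-5-(2-methylpropanoyl)phenyl]methylidene}-N-methylmethanaminium chloride | CC(C)C(=O)c1c(OCc2ccccc2)c(C=[N+](C)C)c(OCc2ccccc2)c(C)c1OC.[Cl-] | intermediate (not isolated)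
6 | 2,6-bis(benzyloxy)-4-methoxy-3-methyl-5-(2-methylpropanoyl)benzaldehyde | CC(C)C(=O)c1c(OCc2ccccc2)c(C=O)c(OCc2ccccc2)c(C)c1OC | intermediate
7 | 1-[2,4-bis(benzyloxy)-3-(hydroxymethyl)-6-methoxy-5-methylphenyl]-2-methylpropan-1-one | CC(C)C(=O)c1c(OCc2ccccc2)c(CO)c(OCc2ccccc2)c(C)c1OC | intermediate
8 | 1-[2,4-bis(benzyloxy)-3-(bromomethyl)-6-methoxy-5-methylphenyl]-2-methylpropan-1-one | CC(C)C(=O)c1c(OCc2ccccc2)c(CBr)c(OCc2ccccc2)c(C)c1OC | intermediate
9 | 1-(2,4,6-trihydroxy-3-methylphenyl)ethanone | CC(=O)c1c(O)cc(O)c(C)c1O | starting material
10 | 1-[4,6-bis(benzyloxy)-2-hydroxy-3-methylphenyl]ethanone | CC(=O)c1c(OCc2ccccc2)cc(OCc2ccccc2)c(C)c1O | intermediate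
11 | 1-[4,6-bis(benzyloxy)-2-methoxy-3-methylphenyl]ethanone | CC(=O)c1c(OCc2ccccc2)cc(OCc2ccccc2)c(C)c1OC | intermediate
12 | N-{[3-acetyl-2,6-bis(benzyloxy)-4-methoxy-5-methylphenyl]methylidene}-N-methylmethanaminium chloride | CC(=O)c1c(OCc2ccccc2)c(C=[N+](C)C)c(OCc2ccccc2)c(C)c1OC.[Cl-] | intermediate (not isolated)
13 | 3-acetyl-2,6-bis(benzyloxy)-4-methoxy-5-methylbenzaldehyde | CC(=O)c1c(OCc2ccccc2)c(C=O)c(OCc2ccccc2)c(C)c1OC | intermediate
14 | 1-[2,4-bis(benzyloxy)-3-(hydroxymethyl)-6-methoxy-5-methylphenyl]ethanone | CC(=O)c1c(OCc2ccccc2)c(CO)c(OCc2ccccc2)c(C)c1OC | intermediate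
15 | 1-[2,4-bis(benzyloxy)-3-(bromomethyl)-6-methoxy-5-methylphenyl]ethanone | CC(=O)c1c(OCc2ccccc2)c(CBr)c(OCc2ccccc2)c(C)c1OC | intermediate
16 | methyl acetoacetate (methyl 3-oxobutanoate) | CC(=O)CC(=O)OC | starting material
17 | sodium lithium dianion of methyl 3-oxobutanoate (deprotonated at C2 and C4) | [Na+].[Li+].[CH2-]C(=O)[CH-]C(=O)OC | intermediate (not isolated)
18 | methyl 5-[2,6-bis(benzyloxy)-4-methoxy-3-methyl-5-(2-methylpropanoyl)phenyl]-3-oxopentanoate | COC(=O)CC(=O)CCc1c(OCc2ccccc2)c(C)c(OC)c(C(=O)C(C)C)c1OCc1ccccc1 | intermediate
19 | sodium enolate of 18 (deprotonated at C2) | [Na+].COC(=O)[CH-]C(=O)CCc1c(OCc2ccccc2)c(C)c(OC)c(C(=O)C(C)C)c1OCc1ccccc1 | intermediate (not isolated)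
20 | methyl (2RS)-2-{[3-acetyl-2,6-bis(benzyloxy)-4-methoxy-5-methylphenyl]methyl}-5-[2,6-bis(benzyloxy)-4-methoxy-3-methyl-5-(2-methylpropanoyl)phenyl]-3-oxopentanoate, racemic at C2 | COC(=O)C(Cc1c(OCc2ccccc2)c(C)c(OC)c(C(C)=O)c1OCc1ccccc1)C(=O)CCc1c(OCc2ccccc2)c(C)c(OC)c(C(=O)C(C)C)c1OCc1ccccc1 | intermediate
21 | (3Z)-1-methoxy-1,3-bis(trimethylsilyloxy)penta-1,3-diene with the ring C aryl group at C5 and the ring A arylmethyl group at C2, ring A acetyl as its trimethylsilyl enol ether; C1=C2 geometry not defined | COC(O[Si](C)(C)C)=C(Cc1c(OCc2ccccc2)c(C)c(OC)c(C(=C)O[Si](C)(C)C)c1OCc1ccccc1)/C(O[Si](C)(C)C)=C/Cc1c(OCc2ccccc2)c(C)c(OC)c(C(=O)C(C)C)c1OCc1ccccc1 | intermediate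
22 | (2R)-2-methylbutanoic acid | CC[C@@H](C)C(=O)O | starting material
23 | (2R)-1-(1H-imidazol-1-yl)-2-methylbutan-1-one | CC[C@@H](C)C(=O)n1ccnc1 | intermediate (not isolated)
24 | (2R)-N-methoxy-N,2-dimethylbutanamide | CC[C@@H](C)C(=O)N(C)OC | intermediate
25 | benzyl alcohol | OCc1ccccc1 | starting material
26 | potassium benzyloxide | [K+].[O-]Cc1ccccc1 | intermediate (not isolated)
27 | benzyl (E)-1,2-dichlorovinyl ether | Cl/C=C(/Cl)OCc1ccccc1 | intermediate
28 | lithium (benzyloxy)acetylide | [Li+].[C-]#COCc1ccccc1 | intermediate (not isolated)
29 | lithium (4R)-1-(benzyloxy)-3-[methoxy(methyl)amino]-4-methylhex-1-yn-3-olate, both configurations at C3 | [Li+].CC[C@@H](C)C([O-])(C#COCc1ccccc1)N(C)OC | intermediate (not isolated)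
30 | (4R)-1-(benzyloxy)-4-methylhex-1-yn-3-one | CC[C@@H](C)C(=O)C#COCc1ccccc1 | intermediate
31 | cycloadduct: cyclohexa-1,4-diene with B1 (acyl)=B6 (OBn), B5 sp3 (H, ring C arm), B4 (OSiMe3)=B3 (ring A arm, acetyl as silyl enol ether), B2 sp3 (OMe, OSiMe3); mixture of diastereomers at B2/B5 | CC[C@@H](C)C(=O)C1=C(OCc2ccccc2)C(Cc2c(OCc3ccccc3)c(C)c(OC)c(C(=O)C(C)C)c2OCc2ccccc2)C(O[Si](C)(C)C)=C(Cc2c(OCc3ccccc3)c(C)c(OC)c(C(=C)O[Si](C)(C)C)c2OCc2ccccc2)C1(OC)O[Si](C)(C)C | intermediate (not isolated)
32 | (2R)-1-[3-{[3-acetyl-2,6-bis(benzyloxy)-4-methoxy-5-methylphenyl]methyl}-6-(benzyloxy)-5-{[2,6-bis(benzyloxy)-4-methoxy-3-methyl-5-(2-methylpropanoyl)phenyl]methyl}-2,4-dihydroxyphenyl]-2-methylbutan-1-one | CC[C@@H](C)C(=O)c1c(O)c(Cc2c(OCc3ccccc3)c(C)c(OC)c(C(C)=O)c2OCc2ccccc2)c(O)c(Cc2c(OCc3ccccc3)c(C)c(OC)c(C(=O)C(C)C)c2OCc2ccccc2)c1OCc1ccccc1 | intermediate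
33 | (2R)-1-[3-[(3-acetyl-2,6-dihydroxy-4-methoxy-5-methylphenyl)methyl]-2,4,6-trihydroxy-5-{[2,6-dihydroxy-4-methoxy-3-methyl-5-(2-methylpropanoyl)phenyl]methyl}phenyl]-2-methylbutan-1-one (CNP0169975.1) | CC[C@@H](C)C(=O)c1c(O)c(Cc2c(O)c(C)c(OC)c(C(C)=O)c2O)c(O)c(Cc2c(O)c(C)c(OC)c(C(=O)C(C)C)c2O)c1O | target

## Step count and least certain steps

Total: 19 steps. Longest linear sequence: 11 steps (1–6, 12, 13, 14, 18, 19).

**Step 18 (key step).** The cycloaddition may be too slow below the temperature at which the benzyl alkynyl ether of 30 starts to rearrange. The donor oxygen raises the LUMO of the alkyne and both reacting termini of the diene are substituted. Protodesilylation of the diene by adventitious moisture would compete with a slow cycloaddition. The fallback abandons the cycloaddition for classical bridge formation. It sets out from 22, 7 and 14 and comes back at 33. Acid 22 is converted (oxalyl chloride, cat. DMF, CH2Cl2) into (2R)-2-methylbutanoyl chloride F1. F1 acylates benzene-1,3,5-triol (AlCl3, CH2Cl2–MeNO2, 0 °C) to (2R)-2-methyl-1-(2,4,6-trihydroxyphenyl)butan-1-one F2, whose optical purity is to be checked at this point. Acid-catalysed Friedel–Crafts benzylation of F2, used in excess, with alcohol 7 (TsOH cat., dioxane, rt) should give the mono-bridged ketone (2R)-1-[3-{[2,6-bis(benzyloxy)-4-methoxy-3-methyl-5-(2-methylpropanoyl)phenyl]methyl}-2,4,6-trihydroxyphenyl]-2-methylbutan-1-one F3. A second benzylation with alcohol 14 gives the tetra-O-benzyl trimer F4, and hydrogenolysis as in step 19 gives 33. The price is statistical control of mono- against bis-benzylation.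

**Step 14.** Enolisation towards C4 may stay incomplete, since the second silylation of a 2-substituted keto ester is the slow one. The isopropyl ketone may be partly silylated, and the crude diene may hydrolyse before use. The fallback sets out from 18 and comes back at 32. Keto ester 18, which has neither the methyl ketone nor a C2 substituent, is silylated under the conditions of step 14 to the (3Z)-bis(silyloxy)diene F5. Cycloaddition with 30 and acid work-up as in step 18 should give the acylresorcinol (2R)-1-[6-(benzyloxy)-5-{[2,6-bis(benzyloxy)-4-methoxy-3-methyl-5-(2-methylpropanoyl)phenyl]methyl}-2,4-dihydroxyphenyl]-2-methylbutan-1-one F6, with hydrogen at B3. Friedel–Crafts benzylation of this most nucleophilic ring position with alcohol 14 (TsOH cat., CH2Cl2, 0 °C) then gives 32.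

**Step 12.** Proton transfer or carbonyl addition between the strongly basic dianion and the ketone-bearing bromide may compete, or displacement at the doubly ortho-substituted benzylic carbon may be slow while 8 decomposes. The fallback sets out from 16 and 8 and comes back at 18. Keto ester 16 is silylated (TMSOTf, Et3N, Et2O, 0 °C) to 1-methoxy-1,3-bis(trimethylsilyloxy)buta-1,3-diene F7. Bromide 8 is ionised with ZnBr2 (10 mol%) in CH2Cl2 at −40 °C in the presence of F7, and the benzylic cation is trapped at the diene terminus (Lewis-acid-promoted alkylation of a silyl dienolate by an SN1-active halide). Aqueous work-up gives 18 without any strong base.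

**Step 9.** Chloroformylation of the methyl ketone through its enol may compete with ring formylation, or attack at the hindered ring position may be sluggish. The fallback sets out from 11 and comes back at 14. Ketone 11 is brominated at its one free ring position (NBS, MeCN, 0 °C) to 1-[2,4-bis(benzyloxy)-3-bromo-6-methoxy-5-methylphenyl]ethanone F8. Suzuki–Miyaura coupling with potassium (acetoxymethyl)trifluoroborate (Pd(OAc)2, RuPhos, K2CO3, dioxane–H2O, 90 °C), with the acetate cleaved in the basic medium, gives alcohol 14 directly and makes step 10 unnecessary.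

**Steps 2 and 7.** The second benzylation may discriminate poorly between the two ortho hydroxyls, with over-alkylation beside it. The fallback sets out from 2 (or 9) and comes back at 3 (or 10). Exhaustive benzylation (BnBr 3.5 equiv, K2CO3, DMF, 60 °C), which raises no regiochemical question, gives 2-methyl-1-[2,4,6-tris(benzyloxy)-3-methylphenyl]propan-1-one F9 from 2, or 1-[2,4,6-tris(benzyloxy)-3-methylphenyl]ethanone F10 from 9. Chelation-controlled cleavage of one ortho benzyl ether with MgBr2·OEt2 (toluene–Et2O, rt → 60 °C) should then remove the benzyl group from the oxygen compressed between methyl and acyl. Its loss relieves the most strain and gives the stronger chelate, leading to 3 (or 10).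

## Further compounds

F1 | step 18 | (2R)-2-methylbutanoyl chloride | CC[C@@H](C)C(Cl)=O
F2 | step 18 | (2R)-2-methyl-1-(2,4,6-trihydroxyphenyl)butan-1-one | CC[C@@H](C)C(=O)c1c(O)cc(O)cc1O
F3 | step 18 | (2R)-1-[3-{[2,6-bis(benzyloxy)-4-methoxy-3-methyl-5-(2-methylpropanoyl)phenyl]methyl}-2,4,6-trihydroxyphenyl]-2-methylbutan-1-one | CC[C@@H](C)C(=O)c1c(O)cc(O)c(Cc2c(OCc3ccccc3)c(C)c(OC)c(C(=O)C(C)C)c2OCc2ccccc2)c1O
F4 | step 18 | (2R)-1-[3-{[3-acetyl-2,6-bis(benzyloxy)-4-methoxy-5-methylphenyl]methyl}-5-{[2,6-bis(benzyloxy)-4-methoxy-3-methyl-5-(2-methylpropanoyl)phenyl]methyl}-2,4,6-trihydroxyphenyl]-2-methylbutan-1-one | CC[C@@H](C)C(=O)c1c(O)c(Cc2c(OCc3ccccc3)c(C)c(OC)c(C(C)=O)c2OCc2ccccc2)c(O)c(Cc2c(OCc3ccccc3)c(C)c(OC)c(C(=O)C(C)C)c2OCc2ccccc2)c1O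
F5 | step 14 | (3Z)-1-methoxy-1,3-bis(trimethylsilyloxy)-5-[2,6-bis(benzyloxy)-4-methoxy-3-methyl-5-(2-methylpropanoyl)phenyl]penta-1,3-diene | COC(O[Si](C)(C)C)=C/C(O[Si](C)(C)C)=C/Cc1c(OCc2ccccc2)c(C)c(OC)c(C(=O)C(C)C)c1OCc1ccccc1
F6 | step 14 | (2R)-1-[6-(benzyloxy)-5-{[2,6-bis(benzyloxy)-4-methoxy-3-methyl-5-(2-methylpropanoyl)phenyl]methyl}-2,4-dihydroxyphenyl]-2-methylbutan-1-one | CC[C@@H](C)C(=O)c1c(O)cc(O)c(Cc2c(OCc3ccccc3)c(C)c(OC)c(C(=O)C(C)C)c2OCc2ccccc2)c1OCc1ccccc1
F7 | step 12 | 1-methoxy-1,3-bis(trimethylsilyloxy)buta-1,3-diene | COC(O[Si](C)(C)C)=CC(O[Si](C)(C)C)=C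
F8 | step 9 | 1-[2,4-bis(benzyloxy)-3-bromo-6-methoxy-5-methylphenyl]ethanone | CC(=O)c1c(OCc2ccccc2)c(Br)c(OCc2ccccc2)c(C)c1OC
F9 | step 2 | 2-methyl-1-[2,4,6-tris(benzyloxy)-3-methylphenyl]propan-1-one | CC(C)C(=O)c1c(OCc2ccccc2)cc(OCc2ccccc2)c(C)c1OCc1ccccc1
F10 | step 7 | 1-[2,4,6-tris(benzyloxy)-3-methylphenyl]ethanone | CC(=O)c1c(OCc2ccccc2)cc(OCc2ccccc2)c(C)c1OCc1ccccc1
A1 | alternative 1 | heptaacetate of the trimer with free hydroxyls at A4 and C4 and the (R)-2-methylbutanoyl group at B1 | CC[C@@H](C)C(=O)c1c(OC(C)=O)c(Cc2c(OC(C)=O)c(C)c(O)c(C(C)=O)c2OC(C)=O)c(OC(C)=O)c(Cc2c(OC(C)=O)c(C)c(O)c(C(=O)C(C)C)c2OC(C)=O)c1OC(C)=O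
A2 | alternative 1 | heptaacetate of the trimer with hydrogen at A4 and C4 | CC[C@@H](C)C(=O)c1c(OC(C)=O)c(Cc2c(OC(C)=O)c(C)cc(C(C)=O)c2OC(C)=O)c(OC(C)=O)c(Cc2c(OC(C)=O)c(C)cc(C(=O)C(C)C)c2OC(C)=O)c1OC(C)=O
A3 | alternative 2 | benzyl 2,4,6-tris(benzyloxy)-3-{[3-acetyl-2,6-bis(benzyloxy)-4-methoxy-5-methylphenyl]methyl}-5-{[2,6-bis(benzyloxy)-4-methoxy-3-methyl-5-(2-methylpropanoyl)phenyl]methyl}benzoate | O=C(OCc1ccccc1)c1c(OCc2ccccc2)c(Cc2c(OCc3ccccc3)c(C)c(OC)c(C(C)=O)c2OCc2ccccc2)c(OCc2ccccc2)c(Cc2c(OCc3ccccc3)c(C)c(OC)c(C(=O)C(C)C)c2OCc2ccccc2)c1OCc1ccccc1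
A4 | alternative 2 | benzyl 2,4,6-trifluoro-3-{[3-acetyl-2,6-bis(benzyloxy)-4-methoxy-5-methylphenyl]methyl}-5-{[2,6-bis(benzyloxy)-4-methoxy-3-methyl-5-(2-methylpropanoyl)phenyl]methyl}benzoate | O=C(OCc1ccccc1)c1c(F)c(Cc2c(OCc3ccccc3)c(C)c(OC)c(C(C)=O)c2OCc2ccccc2)c(F)c(Cc2c(OCc3ccccc3)c(C)c(OC)c(C(=O)C(C)C)c2OCc2ccccc2)c1F
A5 | alternative 3 | the trimer with the three ring B and two ring A hydroxyls as benzyl ethers and ring C hydroxyls free | CC[C@@H](C)C(=O)c1c(OCc2ccccc2)c(Cc2c(OCc3ccccc3)c(C)c(OC)c(C(C)=O)c2OCc2ccccc2)c(OCc2ccccc2)c(Cc2c(O)c(C)c(OC)c(C(=O)C(C)C)c2O)c1OCc1ccccc1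
A6 | alternative 3 | 2-(arylmethyl)malonyl dichloride carrying rings A and B (all five hydroxyls as benzyl ethers) | CC[C@@H](C)C(=O)c1c(OCc2ccccc2)c(Cc2c(OCc3ccccc3)c(C)c(OC)c(C(C)=O)c2OCc2ccccc2)c(OCc2ccccc2)c(CC(C(Cl)=O)C(Cl)=O)c1OCc1ccccc1
A7 | alternative 3 | 5-methoxy-2-methyl-3-(trimethylsilyloxy)hepta-3,5-diene | CC(C)C(O[Si](C)(C)C)=CC(OC)=CC
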